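## The problem

6-Methyl-8-prenylnaringenin (18) is a flavanone. A fully substituted phloroglucinol ring A (hydroxyls at C5 and C7, methyl at C6, prenyl at C8) is fused through C4a–C8a to the dihydropyranone ring C, which carries the 4-hydroxyphenyl ring B at C2. The only stereocentre is C2 (S). It is benzylic and β to the C4 ketone, so base opens ring C to the chalcone by retro-oxa-Michael reaction, and the para hydroxyl of ring B makes the C2–O1 bond ionisable under strong acid or heat. No second stereocentre can relay to C2, so it has to be set by a catalyst and must see no base afterwards. Ring A has no free position: methyl at C6 must be told from prenyl at C8, and the ring oxygen O1 from the C5 hydroxyl, although these sites differ only in their neighbours. The prenyl group excludes hydrogenolysis, boron trihalides and electrophilic oxidants, and in strong protic acid it cyclises onto the C7 hydroxyl, so the phenols must be masked by groups that leave under mild acid. The feature that opens the plan is the unit O1–C8a–C4a–C4: an ortho-oxygenated benzylic carbon on a very electron-rich ring is the heterodiene of an ortho-quinone methide, and C2–C3 with ring B is the vinyl group of 4-hydroxystyrene. The polarities match (C4 electrophilic, C2 a para-hydroxybenzylic cation), and C4 can enter at the aldehyde oxidation level as a methyl ether that is later raised to the ketone.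

## Retrosynthesis

**18 ⇒ 17.** The two O–CH2 bonds of methoxymethyl (MOM) ethers at O5 and O7 are cut last. Benzyl ethers would demand hydrogenolysis and methyl ethers a boron trihalide, both fatal to the prenyl group. MOM ethers survive base, heat and the iridium and ruthenium steps, and leave by mild acid methanolysis. The 4'-hydroxyl stays free because the key step needs it.

**17 ⇒ 16 ⇒ 15.** Only the oxidation level of C4 changes: ketone from carbinol, carbinol from methyl ether. The neighbouring cut, acylation at C4a, would give the ketone directly but gives up the cycloaddition. The price here is two steps, neither of which touches C2, and both C4 epimers converge on one ketone. The forward steps need an ionising hydrolysis mild enough for the MOM ethers and an oxidation that is neutral and tolerant of a free phenol.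

**15 ⇒ 10 + 12.** C3–C4 and O1–C2 are cut together. Cutting O1–C2 alone leads back to a chalcone, whose oxa-Michael closure is reversible and hard to render enantioselective. Cutting C2–C1' would require a chromone and an arylmetal. The double cut divides 15 into the achiral, hexasubstituted salicylaldehyde 10 and the eight-carbon styrene 12, and it forms ring C and the C2 stereocentre in one event. The forward reaction must generate a cationic heterodiene from 10 with an acid weak enough for MOM and prenyl, and it must control the face of C2.

**12 ⇒ 11.** The phenol ester is cut. 4-Hydroxystyrene (12) polymerises on storage, so it is released from the stable acetate 11 just before use.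

**10 ⇒ 9.** The C4a–CHO bond is cut. Phenol-directed ortho-formylation meets only one unsubstituted ring carbon, so no regiochemical question arises. Vilsmeier conditions are avoided because of the acid-labile groups.

**9 ⇒ 7 + 8; 7 ⇒ 6 ⇒ 4 + 5.** The C8 side chain is taken apart at its alkene terminus and then at the ring–CH2 bond. Direct C-prenylation of 4 is shorter but competes with O-alkylation and double alkylation, and a Claisen shift of an O-prenyl ether would deliver the reverse-prenyl isomer. Allyl delivery by [3,3] shift from the symmetric ether 6 is unambiguous (both ortho positions equivalent, para blocked by methyl). Cross-metathesis with 8 then turns allyl into prenyl.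

**4 ⇒ 2 ⇒ 1.** The C–O bond at the future C8a is cut. In 2, the only C–H not ortho to a substituent is the one para to the methyl group, and sterically governed C–H borylation with [Ir(OMe)(cod)]2 followed by oxidation places the third oxygen there. The phenol that becomes O1 is thus born already differentiated from the two MOM-protected oxygens. Selective protection of 2-methylphloroglucinol would not give this pattern, since its least hindered hydroxyl is the one that must stay free. 2-Methylresorcinol (1) is the commercial starting point.

## Roads not taken

**Alternative 1:** Ring A is cut at C4a–C5 and C8–C8a. In the forward sense the C2-configured bromo-dihydropyranone A2 would be annulated with the bis(silyloxy)diene A3, and two eliminations would aromatise the adduct to the silyl-protected flavanone A1.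
- Merits: C2 would come from established asymmetric hetero-Diels–Alder chemistry of an aryl aldehyde and would be in place before ring A exists. Ring A would be born with all substituents in order and with free hydroxyls. A1 is one desilylation from 18, against three steps after the key step in the chosen plan. In these respects this road is better.
- Weak points: A2 is a vinylogous ester and a reluctant dienophile. A3 is a tetrasubstituted, moisture-sensitive diene whose C3=C4 geometry must be controlled. The annulation would probably run stepwise, and the enolate formed after the first bond at C8a can expel O1 and open ring C. The new 5,7-dihydroxyflavanone would also sit in the medium that drives the eliminations, where retro-oxa-Michael racemisation threatens. No close precedent is known for building a phloroglucinol ring on such a pyranone.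
- Comparison: the chosen plan sets against this two stable partners (10 and 12), a bond-forming mode known in racemic form, and a ring A whose substitution is fixed by symmetry early on.

**Alternative 2:** The cut is C4–C4a. Bromine–lithium exchange in the β-aryloxy Weinreb amide A5 and attack of the aryllithium on the amide would close ring C to the tris-MOM flavanone A4.
- Merits: Parham cyclisation onto a Weinreb amide is reliable, the C4 ketone appears directly with no redox adjustment, and C2 is fixed beforehand by known chemistry. In certainty of ring closure and of oxidation level this road is better.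
- Weak points: A4 has no prenyl group. Prenylation at C8 of a finished flavanone would need strongly basic or electrophilic conditions that C2 and the MOM ethers do not tolerate. If the prenyl group were placed before etherification, the C2–O1 bond would have to be made on a phenol flanked by bromine and prenyl, with a secondary carbinol that is benzylic and para-alkoxy-activated. Ionisation and elimination would then erode the stereocentre. The β-aryloxy amide can also lose aryloxide by β-elimination under the exchange conditions.
- Comparison: the chosen plan carries the prenyl group from the start and is convergent, but its enantiocontrol is unproven.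

**Alternative 3:** Three bonds of ring C are cut (C4a–C4, C4–C3, O1–C2). A PdCl2(PPh3)2-catalysed carbonylative Sonogashira coupling–cyclisation of the iodophenol A7 with the arylacetylene A8 would give the flavone A6.
- Merits: this is the most convergent plan, and its ring construction is better precedented than the chosen key step. C4 arrives at the right oxidation level, and A7 would follow from 9 by ortho-iodination, so the early steps are shared.
- Weak points: A6 is flat, so the only stereocentre is still to be made. That would require an enantioselective 1,4-reduction of the C2=C3 bond of a 5-alkoxyflavone beside a prenyl alkene. Hydrogenation catalysts are likely to saturate the side chain or over-reduce the ketone. Closure to the five-membered aurone also competes with flavone formation.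
- Comparison: the chosen plan forms ring and stereocentre in one operation and needs no reduction near the prenyl group. In reliability of the ring construction itself, Alternative 3 is superior.

Key step: step 8

Assumption: the sense of induction of the chiral phosphoric acid in step 8 cannot be predicted with confidence. The route is written with the (R)-acid, and its enantiomer is to be used if the (2R) series results.

## Steps

Step 1
Reactants: 1 2-methylresorcinol
Product: 2 1,3-bis(methoxymethoxy)-2-methylbenzene
Conditions: NaH, MOMCl, DMF, 0 °C → rt
Reagents that add atoms: chloromethyl methyl ether, COCCl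
Why: Williamson-type O-alkylation of both phenoxides gives the bis-acetal; MOM is chosen because it withstands the later basic, thermal and metal-catalysed steps and leaves by mild acid methanolysis.

Step 2
Reactants: 2 1,3-bis(methoxymethoxy)-2-methylbenzene
Product: 4 3,5-bis(methoxymethoxy)-4-methylphenol, via arylboronic pinacol ester 3 (not isolated)
Conditions: [Ir(OMe)(cod)]2 (1.5 mol%), 4,4'-di-tert-butyl-2,2'-bipyridine (3 mol%), B2pin2, THF, 80 °C; then aq. NaOH, 30% H2O2, 0 °C → rt
Reagents that add atoms: bis(pinacolato)diboron, CC1(C)OB(OC1(C)C)B1OC(C)(C)C(C)(C)O1 (its boron is carried only in 3); hydrogen peroxide, OO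
Why: Sterically governed aromatic C–H borylation attacks the only C–H that is not ortho to a substituent, and alkaline peroxide then oxidises the C–B bond with aryl migration from boron to oxygen; MOM ethers are inert to both stages.

Step 3
Reactants: 4 3,5-bis(methoxymethoxy)-4-methylphenol; 5 allyl bromide
Product: 6 5-(allyloxy)-1,3-bis(methoxymethoxy)-2-methylbenzene
Conditions: K2CO3, acetone, reflux
Reagents that add atoms: none
Why: Williamson ether synthesis on the single free phenol.

Step 4
Reactants: 6 5-(allyloxy)-1,3-bis(methoxymethoxy)-2-methylbenzene
Product: 7 2-allyl-3,5-bis(methoxymethoxy)-4-methylphenol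
Conditions: PhNEt2, 190 °C
Reagents that add atoms: none
Why: Aromatic Claisen rearrangement ([3,3] shift, then tautomerisation) delivers the allyl group to an ortho carbon; the two ortho positions are equivalent and the para position is blocked by methyl, so one product is expected, and aryl MOM ethers tolerate neutral thermolysis in an amine solvent.

Step 5
Reactants: 7 2-allyl-3,5-bis(methoxymethoxy)-4-methylphenol; 8 2-methyl-2-butene
Product: 9 3,5-bis(methoxymethoxy)-4-methyl-2-(3-methylbut-2-en-1-yl)phenol
Conditions: second-generation Grubbs catalyst RuCl2(=CHPh)(H2IMes)(PCy3) (3 mol%), 2-methyl-2-butene (excess), CH2Cl2, 40 °C, sealed tube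
Reagents that add atoms: none
Why: Olefin cross-metathesis of the terminal alkene with excess 2-methyl-2-butene exchanges the CH2 terminus for an isopropylidene group with loss of propene; free phenols and MOM ethers are tolerated by the ruthenium carbene.

Step 6
Reactants: 9 3,5-bis(methoxymethoxy)-4-methyl-2-(3-methylbut-2-en-1-yl)phenol
Product: 10 2-hydroxy-4,6-bis(methoxymethoxy)-5-methyl-3-(3-methylbut-2-en-1-yl)benzaldehyde
Conditions: MgCl2, Et3N, (CH2O)n, MeCN, reflux; aq. NH4Cl work-up
Reagents that add atoms: paraformaldehyde (as formaldehyde), C=O
Why: Magnesium-mediated ortho-formylation (Casnati–Skattebøl): the magnesium phenoxide delivers formaldehyde to the only free ring carbon and a second formaldehyde oxidises the benzylic alkoxide by hydride transfer; the basic medium leaves MOM ethers and the prenyl group untouched.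

Step 7
Reactants: 11 4-acetoxystyrene
Product: 12 4-hydroxystyrene
Conditions: K2CO3 (cat.), MeOH, 0 °C; extracted into toluene with a trace of BHT and used at once
Reagents that add atoms: none
Why: Base-catalysed methanolysis of the aryl acetate; the cold, brief treatment and immediate use keep the polymerisation-prone vinylphenol intact.

Step 8
Reactants: 10 2-hydroxy-4,6-bis(methoxymethoxy)-5-methyl-3-(3-methylbut-2-en-1-yl)benzaldehyde; 12 4-hydroxystyrene
Product: 15 4-[(2S,4RS)-4-methoxy-5,7-bis(methoxymethoxy)-6-methyl-8-(3-methylbut-2-en-1-yl)chroman-2-yl]phenol, via dimethyl acetal 13 (not isolated), via methoxy ortho-quinone methide cation 14 (not isolated)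
Conditions: HC(OMe)3 (2 equiv), (R)-TRIP [(R)-3,3'-bis(2,4,6-triisopropylphenyl)-1,1'-binaphthyl-2,2'-diyl hydrogen phosphate] (10 mol%), 5 Å MS, toluene, −20 °C, slow addition of 12 (2 equiv)
Reagents that add atoms: trimethyl orthoformate, COC(OC)OC
Why: Proposed new method: the orthoformate first acetalises the aldehyde, and the chiral phosphoric acid then ionises the acetal to the ortho-hydroxyaryl methoxycarbenium ion 14 (an O-methylated ortho-quinone methide), which is stabilised by O1, O5 and O7 and paired with the chiral phosphate. The terminal carbon of 12 attacks C4 (C3–C4 bond) and leaves a para-hydroxybenzylic cation, equivalent after proton transfer to a para-quinone methide; O1 then adds to C2, so the two bonds form in an asynchronous inverse-electron-demand oxa-[4+2] and the six-membered ring C closes by 6-exo-trig attack of the phenol oxygen on the quinone methide carbon. The closest known reaction types are the acid-promoted three-component coupling of salicylaldehydes, trimethyl orthoformate and styrenes to racemic 2-aryl-4-methoxychromans, chiral phosphoric acid-catalysed [4+2] cycloadditions of ortho-quinone methides with hydroxystyrenes, and chiral phosphoric acid-catalysed 1,6-additions to para-quinone methides; their combination on an acetal-derived cation is the new element. C2 is set in the ring closure by the phosphate, which is hydrogen-bonded to the 4'-oxygen and to O1–H and so shields one face of the planar C2; C4 forms without control and is erased in step 10. Regiochemistry needs nothing beyond polarity (nucleophilic styrene terminus to cationic C4, O1 to benzylic C2). Chemoselectivity over the prenyl alkene rests on the higher nucleophilicity of the hydroxystyrene and on geometry, since the C8 side chain cannot reach C4 of its own ring, and the fully substituted ring A offers no site for Friedel–Crafts self-condensation. The weak acid at low temperature should leave the MOM ethers and the prenyl group intact.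

Step 9
Reactants: 15 4-[(2S,4RS)-4-methoxy-5,7-bis(methoxymethoxy)-6-methyl-8-(3-methylbut-2-en-1-yl)chroman-2-yl]phenol
Product: 16 (2S,4RS)-2-(4-hydroxyphenyl)-5,7-bis(methoxymethoxy)-6-methyl-8-(3-methylbut-2-en-1-yl)chroman-4-ol
Conditions: PPTS (cat.), THF/H2O, rt; crude product taken on
Reagents that add atoms: water, O
Why: SN1 solvolysis: the C4 methyl ether ionises under very mild acid because the cation is a 2,4,6-trioxygenated benzylic cation, and water in large excess captures it; the acid is too weak to cleave aryl MOM ethers or the C2–O1 bond, so C2 is untouched and both C4 epimers are acceptable.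

Step 10
Reactants: 16 (2S,4RS)-2-(4-hydroxyphenyl)-5,7-bis(methoxymethoxy)-6-methyl-8-(3-methylbut-2-en-1-yl)chroman-4-ol
Product: 17 (2S)-2-(4-hydroxyphenyl)-5,7-bis(methoxymethoxy)-6-methyl-8-(3-methylbut-2-en-1-yl)chroman-4-one
Conditions: activated MnO2 (excess), CH2Cl2, rt
Reagents that add atoms: none
Why: MnO2 oxidation is selective for benzylic carbinols and runs under neutral heterogeneous conditions, which spare the free phenol, the prenyl group and the MOM ethers and give no base to open ring C; both C4 epimers converge on one ketone.

Step 11
Reactants: 17 (2S)-2-(4-hydroxyphenyl)-5,7-bis(methoxymethoxy)-6-methyl-8-(3-methylbut-2-en-1-yl)chroman-4-one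
Product: 18 6-methyl-8-prenylnaringenin, (2S)-5,7-dihydroxy-2-(4-hydroxyphenyl)-6-methyl-8-(3-methylbut-2-en-1-yl)chroman-4-one
Conditions: HCl (1 M in MeOH), rt → 40 °C
Reagents that add atoms: none
Why: Acid-catalysed transacetalisation to methanol removes both aryl MOM ethers as dimethoxymethane, the peri C5 ether going first with help from the C4 carbonyl; dilute acid near room temperature is chosen to avoid protonation of the prenyl alkene and ionisation at C2.

## Compound list

1 | 2-methylresorcinol | Cc1c(O)cccc1O | starting material
2 | 1,3-bis(methoxymethoxy)-2-methylbenzene | COCOc1cccc(OCOC)c1C | intermediate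
3 | 2-[3,5-bis(methoxymethoxy)-4-methylphenyl]-4,4,5,5-tetramethyl-1,3,2-dioxaborolane | COCOc1cc(B2OC(C)(C)C(C)(C)O2)cc(OCOC)c1C | intermediate
4 | 3,5-bis(methoxymethoxy)-4-methylphenol | COCOc1cc(O)cc(OCOC)c1C | intermediate
5 | allyl bromide | C=CCBr | starting material
6 | 5-(allyloxy)-1,3-bis(methoxymethoxy)-2-methylbenzene | C=CCOc1cc(OCOC)c(C)c(OCOC)c1 | intermediate
7 | 2-allyl-3,5-bis(methoxymethoxy)-4-methylphenol | C=CCc1c(O)cc(OCOC)c(C)c1OCOC | intermediate
8 | 2-methyl-2-butene | CC=C(C)C | starting material
9 | 3,5-bis(methoxymethoxy)-4-methyl-2-(3-methylbut-2-en-1-yl)phenol | CC(C)=CCc1c(O)cc(OCOC)c(C)c1OCOC | intermediate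
10 | 2-hydroxy-4,6-bis(methoxymethoxy)-5-methyl-3-(3-methylbut-2-en-1-yl)benzaldehyde | CC(C)=CCc1c(O)c(C=O)c(OCOC)c(C)c1OCOC | intermediate
11 | 4-acetoxystyrene | C=Cc1ccc(OC(C)=O)cc1 | starting material
12 | 4-hydroxystyrene | C=Cc1ccc(O)cc1 | intermediate
13 | 2-(dimethoxymethyl)-3,5-bis(methoxymethoxy)-4-methyl-6-(3-methylbut-2-en-1-yl)phenol (dimethyl acetal of 10) | COC(OC)c1c(O)c(CC=C(C)C)c(OCOC)c(C)c1OCOC | intermediate
14 | [2-hydroxy-4,6-bis(methoxymethoxy)-5-methyl-3-(3-methylbut-2-en-1-yl)phenyl]methylidene(methyl)oxonium, the O-methylated ortho-quinone methide cation, paired with the chiral phosphate | C[O+]=Cc1c(O)c(CC=C(C)C)c(OCOC)c(C)c1OCOC | intermediate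
15 | 4-[(2S,4RS)-4-methoxy-5,7-bis(methoxymethoxy)-6-methyl-8-(3-methylbut-2-en-1-yl)chroman-2-yl]phenol | CC(C)=CCc1c(OCOC)c(C)c(OCOC)c2c1O[C@H](c1ccc(O)cc1)CC2OC | intermediate
16 | (2S,4RS)-2-(4-hydroxyphenyl)-5,7-bis(methoxymethoxy)-6-methyl-8-(3-methylbut-2-en-1-yl)chroman-4-ol | CC(C)=CCc1c(OCOC)c(C)c(OCOC)c2c1O[C@H](c1ccc(O)cc1)CC2O | intermediate
17 | (2S)-2-(4-hydroxyphenyl)-5,7-bis(methoxymethoxy)-6-methyl-8-(3-methylbut-2-en-1-yl)chroman-4-one | CC(C)=CCc1c(OCOC)c(C)c(OCOC)c2c1O[C@H](c1ccc(O)cc1)CC2=O | intermediate
18 | 6-methyl-8-prenylnaringenin, (2S)-5,7-dihydroxy-2-(4-hydroxyphenyl)-6-methyl-8-(3-methylbut-2-en-1-yl)chroman-4-one | CC(C)=CCc1c(O)c(C)c(O)c2c1O[C@H](c1ccc(O)cc1)CC2=O | target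

## Step count and least certain steps

Total step count: 11. Longest linear sequence: 10 steps (steps 1–6 and 8–11, from 1 to 18); step 7 is a one-step side branch.

**Step 8 (key step, proposed new method).**
- What may go wrong: facial discrimination in the O1–C2 closure may be poor, because the ion pair is loosely organised and the C4 centre formed first may couple to C2 in a matched and a mismatched sense, so the two C4 epimers could carry different enantiomeric purity. Cationic oligomerisation of the hydroxystyrene may compete. The product may ionise again at C4 and capture a second styrene. Ionisation of the acetal may be slow with so weak an acid.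
- Fallback (known chemistry): set out from 10 and 12 and run the coupling without asymmetric induction, as the known Sc(OTf)3-catalysed three-component chroman synthesis with trimethyl orthoformate. This gives the racemic 4-methoxyflavan F1. Hydrolysis as in step 9 gives the racemic flavan-4-ol F2, and MnO2 oxidation as in step 10 gives the racemic bis-MOM flavanone F3. Resolution of F3 by preparative chromatography on a polysaccharide chiral stationary phase returns the route to 17; the (2R)-enantiomer F4 is set aside.

**Step 9.**
- What may go wrong: the C4 cation may lose a C3 proton instead of being captured by water (elimination to the 2H-chromene), the exchange may stop at equilibrium, and some MOM loss may occur if the acid has to be strengthened. The acid-labile carbinol may also decompose during the oxidation of step 10.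
- Fallback: set out from 15 and acetylate the 4'-hydroxyl (Ac2O, pyridine) to the 4'-acetate F5. Oxidise the C4 ether directly with DDQ in wet CH2Cl2: hydride abstraction at C4, the established site of DDQ attack in 5,7-dioxygenated flavans, is followed by hydration and collapse of the hemiketal. This gives the 4'-acetoxy flavanone F6. Under the conditions of step 11, F6 loses the acetate together with both MOM groups and the route comes back at 18. This detour bypasses 16 and 17 and therefore also covers step 10.

**Step 11.**
- What may go wrong: protonation of the prenyl alkene may lead to cyclisation onto the freed C7 hydroxyl or to addition of methanol, and prolonged acid may slowly ionise the C2–O1 bond and erode the configuration.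
- Fallback: set out from 17 and treat it with TMSOTf and 2,2'-bipyridyl in CH2Cl2 at 0 °C. This non-protic exchange converts aryl MOM ethers into aryl trimethylsilyl ethers and also silylates the 4'-hydroxyl, giving the tris(trimethylsilyl) ether F7. Stirring F7 with water cleaves the silyl ethers and the route comes back at 18.

**Step 4 (with steps 3 and 5, the prenyl installation).**
- What may go wrong: partial loss of MOM groups at 190 °C if traces of acid are present, and attrition over three steps for one side chain.
- Fallback: set out from 4 and alkylate its sodium phenoxide (NaH, toluene, rt) with prenyl bromide. The tight ion pair in a non-polar solvent favours ortho C-alkylation, the two ortho positions are equivalent and the para position is blocked. The route comes back at 9 without any new compound (F0). The cost is competing O-alkylation and double alkylation, which is why this is not the main route.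

## Further compounds

F1 | step 8 | racemic 4-[4-methoxy-5,7-bis(methoxymethoxy)-6-methyl-8-(3-methylbut-2-en-1-yl)chroman-2-yl]phenol | CC(C)=CCc1c(OCOC)c(C)c(OCOC)c2c1OC(c1ccc(O)cc1)CC2OC
F2 | step 8 | racemic 2-(4-hydroxyphenyl)-5,7-bis(methoxymethoxy)-6-methyl-8-(3-methylbut-2-en-1-yl)chroman-4-ol | CC(C)=CCc1c(OCOC)c(C)c(OCOC)c2c1OC(c1ccc(O)cc1)CC2O
F3 | step 8 | racemic 2-(4-hydroxyphenyl)-5,7-bis(methoxymethoxy)-6-methyl-8-(3-methylbut-2-en-1-yl)chroman-4-one | CC(C)=CCc1c(OCOC)c(C)c(OCOC)c2c1OC(c1ccc(O)cc1)CC2=O
F4 | step 8 | (2R)-2-(4-hydroxyphenyl)-5,7-bis(methoxymethoxy)-6-methyl-8-(3-methylbut-2-en-1-yl)chroman-4-one | CC(C)=CCc1c(OCOC)c(C)c(OCOC)c2c1O[C@@H](c1ccc(O)cc1)CC2=O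
F5 | step 9 | 4-[(2S,4RS)-4-methoxy-5,7-bis(methoxymethoxy)-6-methyl-8-(3-methylbut-2-en-1-yl)chroman-2-yl]phenyl acetate | CC(C)=CCc1c(OCOC)c(C)c(OCOC)c2c1O[C@H](c1ccc(OC(C)=O)cc1)CC2OC
F6 | step 9 | 4-[(2S)-5,7-bis(methoxymethoxy)-6-methyl-8-(3-methylbut-2-en-1-yl)-4-oxochroman-2-yl]phenyl acetate | CC(C)=CCc1c(OCOC)c(C)c(OCOC)c2c1O[C@H](c1ccc(OC(C)=O)cc1)CC2=O
F7 | step 11 | (2S)-6-methyl-8-(3-methylbut-2-en-1-yl)-5,7-bis(trimethylsilyloxy)-2-[4-(trimethylsilyloxy)phenyl]chroman-4-one | CC(C)=CCc1c(O[Si](C)(C)C)c(C)c(O[Si](C)(C)C)c2c1O[C@H](c1ccc(O[Si](C)(C)C)cc1)CC2=O
F0 | step 4 | none | none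
A1 | alternative 1 | (S)-4'-O-(tert-butyldimethylsilyl)-6-methyl-8-prenylnaringenin | CC(C)=CCc1c(O)c(C)c(O)c2c1O[C@H](c1ccc(O[Si](C)(C)C(C)(C)C)cc1)CC2=O
A2 | alternative 1 | (S)-5-bromo-2-[4-(tert-butyldimethylsilyloxy)phenyl]-2,3-dihydro-4H-pyran-4-one | O1[C@H](c2ccc(O[Si](C)(C)C(C)(C)C)cc2)CC(=O)C(Br)=C1
A3 | alternative 1 | 1-methoxy-2,7-dimethyl-1,3-bis(trimethylsilyloxy)octa-1,3,6-triene | COC(O[Si](C)(C)C)=C(C)C(O[Si](C)(C)C)=CCC=C(C)C
A4 | alternative 2 | (S)-5,7-bis(methoxymethoxy)-2-[4-(methoxymethoxy)phenyl]-6-methylchroman-4-one | c1c(OCOC)c(C)c(OCOC)c2c1O[C@H](c1ccc(OCOC)cc1)CC2=O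
A5 | alternative 2 | (S)-3-[2-bromo-3,5-bis(methoxymethoxy)-4-methylphenoxy]-N-methoxy-3-[4-(methoxymethoxy)phenyl]-N-methylpropanamide | CON(C)C(=O)C[C@H](Oc1cc(OCOC)c(C)c(OCOC)c1Br)c1ccc(OCOC)cc1
A6 | alternative 3 | 5,7-bis(methoxymethoxy)-2-[4-(methoxymethoxy)phenyl]-6-methyl-8-(3-methylbut-2-en-1-yl)-4H-chromen-4-one | CC(C)=CCc1c(OCOC)c(C)c(OCOC)c2c1OC(c1ccc(OCOC)cc1)=CC2=O
A7 | alternative 3 | 2-iodo-3,5-bis(methoxymethoxy)-4-methyl-6-(3-methylbut-2-en-1-yl)phenol | CC(C)=CCc1c(O)c(I)c(OCOC)c(C)c1OCOC
A8 | alternative 3 | 1-ethynyl-4-(methoxymethoxy)benzene | C#Cc1ccc(OCOC)cc1
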